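I decide to count chains rather than follow each flask through time, because a length is monomer in chains divided by chains begun.

common to all: initiator 0.14 mM

| flask | free monomer | impurity | remark | time |
|---|---|---|---|---|
| green | 28 mM (fed, over 4.0 min) | 13 µM | run made earlier |  |
| ochre | 28 mM (fed, over 4.0 min) | 28 µM | run made earlier |  |
| midnight | 28 mM (fed, over 4.0 min) | 19 µM |  | 1.5 h |
| spring | 28 mM (fed, over 1.2 min) | 19 µM |  | 1.5 h |

| run | time / min | monomer in chains / % | free monomer / % |
|---|---|---|---|
| green | 10.0 | 42.2 | 57.5 |
| green | 20.0 | 73.7 | 25.8 |
| green | 25.0 | 82.2 | 18.5 |
| green | 40.0 | 94.4 | 5.2 |
| green | 50.0 | 96.7 | 3.6 |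
| ochre | 4.00 | 8.6 | 91.5 |
| ochre | 8.00 | 29.3 | 71.1 |
| ochre | 12.0 | 46.4 | 54.3 |
| ochre | 20.0 | 68.9 | 30.5 |
| ochre | 30.0 | 84.8 | 15.2 |
| ochre | 50.0 | 95.7 | 3.7 |

(scatter of a reading: 0.5 percentage points)

- the average divides the monomer in chains by the number of chains begun, living and dead together
- the earlier runs were read with a standard deviation of 0.5 percentage points
- the earlier runs do not show the number of chains; that part of a forecast is a guess

- which of the two ends with the longer chains by the average number of monomer units in a chain (chains begun, living or dead) ("neither" if they lie within 10%) (midnight / spring / neither)
- average number of monomer units in a chain (chains begun, living or dead) at the end, midnight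
- average number of monomer units in a chain (chains begun, living or dead) at the end, spring

Late in each run free monomer falls by a steady fraction per minute (pseudo-first-order). I read 0.0801 min⁻¹ in green and 0.0703 min⁻¹ in ochre, a ratio of 1.14. Initiator minus impurity stands in the ratio 1.13 between these runs, so I read each impurity as removing one chain starter.

Call initiator minus impurity the working initiator: midnight and spring each have 0.121 mM. Their slope is then 0.0763 min⁻¹, and 1.5 h is worth 2.98 powers of ten, so nearly all the charge ends in chains. The length is therefore the charge of free monomer per working initiator, 231.

The weak link is the count of chains, which the runs do not show. If impurity kills growing chains instead, those chains still count as begun, and the length is 200. I reforge the link as a bracket: neither end contains the dosing time, so I commit to neither, and my guess is the upper end, 231, for both flasks.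

The forecast also says neither, but with 220 for midnight and 213 for spring, each lower than my figure. On the gap it says: “Faster dosing favours initiation slightly”.

The flask gives neither, with 231 for midnight and 231 for spring, beside the reckoned 231.

    free monomer + initiator → living end + monomer in chains (k = 41.0 M⁻¹ min⁻¹)
    free monomer + living end → monomer in chains + living end, rate k2*[living end]*[free monomer] (k = 610 M⁻¹ min⁻¹)
    initiator + impurity → spent initiator (k = 1.30 × 10⁵ M⁻¹ min⁻¹)

In midnight, taking each step alone with the other charges held, the half-life of initiator is 0.28 min by impurity, shorter than the 0.604 min by the chain-starting step with the whole charge of free monomer. At the end spent initiator stands at 0.0190 mM in midnight and 0.0190 mM in spring, living ends at 0.121 mM and 0.121 mM. Spring's length has moved by 23.1 at initiator 0.129 mM or 0.154 mM, while the drawn-out feed makes no difference to it. For the neighbour, spring with 7.0 mM of free monomer, the working initiator gives 57.9; the flask gives 58.2.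

All runs are calculated on assumed constants; scatter was added.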